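## Retrosynthetic overview
1. 13 ⇒ 11: both Me2C–O units are read as lactone carbonyls (a δ-lactone on ring A, an α-pyranone on ring B). One global MeMgBr addition sets all four methyl groups, and ring D re-closes on mild acid.
2. 11 ⇒ 3 + 8 + one carbon from DMF: Friedel–Crafts bond C4–C4a, then C-2 insertion. Ring C closes onto the only free ortho-OH, which fixes the 6-alkyl pattern.
3. 8 ⇒ 4 + malic acid (key step): the α-pyranone (future ring D) and a γ-lactone (acyl donor and 2'-OH mask) form in one operation.
4. 3 ⇒ 1 + 2: hydroarylation and lactonisation.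
5. Ring order: δ-lactone on A, in parallel with α-pyranone + γ-lactone on B (one pot) → ring C → ring D.

Assumption: the target SMILES has no stereocentre and its only non-aromatic C=C lies in a ring. The compound is therefore achiral and no enantiocontrol is needed.

## Route

Step 1
Reactants: 1 phloroglucinol (benzene-1,3,5-triol, 1.5 equiv); 2 acrylic acid
Product: 3 5,7-dihydroxychroman-2-one (5,7-dihydroxy-3,4-dihydrocoumarin)
Conditions: Amberlyst-15, BHT (trace), toluene/1,4-dioxane, reflux, Dean–Stark, 8 h
Reagents that add atoms: none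
Why: Acid-catalysed hydroarylation–lactonisation (Friedel–Crafts-type conjugate addition of the arene to acrylic acid plus ring closure, the reaction type that turns resorcinol into 7-hydroxydihydrocoumarin) is fast on the more nucleophilic, C3-symmetric 1, so only one mono-adduct can form and the excess of 1 holds back a second annulation; no stereocentre arises.

Step 2 (key step)
Reactants: 4 2,4-dihydroxyphenylacetic acid; 5 DL-malic acid (racemic)
Product: 8 2H-furo[3,2-g]chromene-2,7(3H)-dione (2-oxo-2,3-dihydropsoralen), via formylacetic acid 6 (not isolated), via coumarin-6-ylacetic acid 7 (not isolated)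
Conditions: conc. H2SO4, 95–100 °C, 1.5 h (until CO evolution stops); pour on ice, filter, dry in vacuo at 60 °C
Reagents that add atoms: none
Why: von Pechmann condensation: hot H2SO4 decarbonylates malic acid to formylacetic acid 6, which attacks the 4-substituted resorcinol 4 at C-5 (ortho/para to the two OH groups and unhindered, the same linear orientation as in the classical dihydropsoralen synthesis from 6-hydroxycoumaran) to give 7, and the o-hydroxyarylacetic acid unit of 7 lactonises in the same dehydrating medium, so the α-pyranone and the γ-lactone form in one operation without a protecting group; no stereocentre arises.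

Step 3
Reactants: 3 5,7-dihydroxychroman-2-one; 8 2H-furo[3,2-g]chromene-2,7(3H)-dione
Product: 11 5-hydroxy-9-(7-hydroxy-2-oxo-2H-chromen-6-yl)-3,4-dihydro-2H,10H-pyrano[2,3-f]chromene-2,10-dione, via deoxybenzoin 9 (not isolated), via enaminoketone 10 (not isolated)
Conditions: BF3·OEt2 (solvent), 80 °C, 2 h; cool to 10 °C, DMF, then MsCl (3 equiv), 55→70 °C, 2 h; ice-water, filter
Reagents that add atoms: N,N-dimethylformamide, CN(C)C=O (supplies C-2 with its H)
Why: Friedel–Crafts acylation followed by Vilsmeier-type C1 insertion (the one-pot deoxybenzoin-to-isoflavone protocol): the strained aryl γ-lactone of 8 transfers its acyl group, without forming water that could scramble the δ-lactone, to C-8 of 3 (ortho to one and para to the other free OH, the site at which 5,7-dihydroxycoumarins are acylated), the activated CH2 of 9 is aminomethylenated by the DMF/MsCl iminium salt, and the only free ortho-OH closes ring C by 6-endo-trig addition–elimination (attack by the 2'-OH would be 5-endo-trig), which places the chain at C-6.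

Step 4
Reactants: 11 bis-lactone isoflavone
Product: 13 5,7-dihydroxy-6-(3-hydroxy-3-methylbutyl)-3-(7-hydroxy-2,2-dimethyl-2H-chromen-6-yl)-4H-chromen-4-one (target), via ring-opened Z-hexaol 12 (not isolated)
Conditions: MeMgBr (12 equiv, 3 M in Et2O), THF, −20 °C → rt, 4 h; AcOH (excess), 0 °C → rt, 2 h
Reagents that add atoms: methylmagnesium bromide, C[Mg]Br
Why: Double Grignard addition to each lactone (the classical coumarin → 2,2-dimethyl-2H-chromene and dihydrocoumarin → 3-hydroxy-3-methylbutylphenol conversions) is chemoselective because the two phenols and then O-5 become magnesium phenoxides that turn the chromone into a chelated, doubly vinylogous carboxylate far less electrophilic than the aryl ester carbonyls, and on the AcOH quench only the (Z)-allylic tertiary carbinol of 12, whose cation is an o/p-oxygen-stabilised protonated o-quinone methide, ionises and is captured by the 4'-OH (SN1/oxa-6π closure) while the saturated tertiary alcohol stays intact; no stereocentre arises.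

## Compound list
1 | phloroglucinol | Oc1cc(O)cc(O)c1 | starting material
2 | acrylic acid | C=CC(=O)O | starting material
3 | 5,7-dihydroxychroman-2-one | O=C1CCc2c(O)cc(O)cc2O1 | intermediate
4 | 2,4-dihydroxyphenylacetic acid | OC(=O)Cc1ccc(O)cc1O | starting material
5 | DL-malic acid (racemic) | OC(=O)CC(O)C(=O)O | starting material
6 | 3-oxopropanoic acid (formylacetic acid) | O=CCC(=O)O | intermediate (not isolated)
7 | (7-hydroxy-2-oxo-2H-chromen-6-yl)acetic acid | OC(=O)Cc1cc2ccc(=O)oc2cc1O | intermediate (not isolated)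
8 | 2H-furo[3,2-g]chromene-2,7(3H)-dione | O=C1Cc2cc3ccc(=O)oc3cc2O1 | intermediate
9 | 5,7-dihydroxy-8-[(7-hydroxy-2-oxo-2H-chromen-6-yl)acetyl]chroman-2-one | O=C1CCc2c(O)cc(O)c(C(=O)Cc3cc4ccc(=O)oc4cc3O)c2O1 | intermediate (not isolated)
10 | (E)-α-(dimethylaminomethylene) derivative of 9 | O=C1CCc2c(O)cc(O)c(C(=O)/C(=C/N(C)C)c3cc4ccc(=O)oc4cc3O)c2O1 | intermediate (not isolated)
11 | 5-hydroxy-9-(7-hydroxy-2-oxo-2H-chromen-6-yl)-3,4-dihydro-2H,10H-pyrano[2,3-f]chromene-2,10-dione | O=C1CCc2c(O)cc3occ(-c4cc5ccc(=O)oc5cc4O)c(=O)c3c2O1 | intermediate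
12 | 3-{2,4-dihydroxy-5-[(1Z)-3-hydroxy-3-methylbut-1-enyl]phenyl}-5,7-dihydroxy-6-(3-hydroxy-3-methylbutyl)-4H-chromen-4-one | CC(C)(O)CCc1c(O)cc2occ(-c3cc(/C=C\C(C)(C)O)c(O)cc3O)c(=O)c2c1O | intermediate (not isolated)
13 | 5,7-dihydroxy-6-(3-hydroxy-3-methylbutyl)-3-(7-hydroxy-2,2-dimethyl-2H-chromen-6-yl)-4H-chromen-4-one | CC(C)(O)CCc1c(O)cc2occ(-c3cc4c(cc3O)OC(C)(C)C=C4)c(=O)c2c1O | target

## Summary
Total step count: 4. Longest linear sequence: 3 (4 → 8 → 11 → 13, or 1 → 3 → 11 → 13).

## Steps most likely to fail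

**Step 4.**
- Risk: MeMgBr may attack C-2 or C-4 of the isoflavone or add 1,4 to the coumarin. The 7-oxidocoumarin may also be too sluggish.
- Fallback: give up the coumarin as ring-D precursor and build ring D last by an aldol/oxa-6π chromenylation. It sets out from 3 (with 4 in place of 8) and comes back at 13.
- The conditions of step 3 applied to 3 and 4 give the deoxybenzoin 8-[(2,4-dihydroxyphenyl)acetyl]-5,7-dihydroxychroman-2-one F1.
- After DMF/MsCl this becomes 9-(2,4-dihydroxyphenyl)-5-hydroxy-3,4-dihydro-2H,10H-pyrano[2,3-f]chromene-2,10-dione F2.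
- Its single, very reactive aryl alkanoate lactone is opened with MeMgBr at −40 °C to 3-(2,4-dihydroxyphenyl)-5,7-dihydroxy-6-(3-hydroxy-3-methylbutyl)-4H-chromen-4-one F3.
- F3 is condensed with 3-methylbut-2-enal (ethylenediammonium diacetate, toluene, 80 °C). The pyran closes at C-5'/O-4', the orientation seen for 3,4-dioxygenated phenols, and gives 13.

**Step 3.**
- Risk: acylation at C-6 instead of C-8 of 3, cyclodehydration of 9 through its free 2'-OH to a 2-arylbenzofuran, or a lazy acyl donor.
- Fallback: make the C3–C1' bond by cross-coupling instead of the C4–C4a bond by acylation. It sets out from 3 and comes back at 11.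
- Acetylation of 3 (AcOH, BF3·OEt2, 80 °C) gives 8-acetyl-5,7-dihydroxychroman-2-one F4, whose regiochemistry is checked at this simple stage.
- DMF-DMA (THF, 40 °C) gives the enaminone 8-[(E)-3-(dimethylamino)acryloyl]-5,7-dihydroxychroman-2-one F5.
- I2 (CHCl3, rt) closes and iodinates it to 5-hydroxy-9-iodo-3,4-dihydro-2H,10H-pyrano[2,3-f]chromene-2,10-dione F6.
- In parallel, 4-bromoresorcinol and malic acid (H2SO4) give 6-bromo-7-hydroxycoumarin F7.
- Miyaura borylation of F7 (B2pin2, KOAc, Pd(dppf)Cl2) gives 7-hydroxy-6-(4,4,5,5-tetramethyl-1,3,2-dioxaborolan-2-yl)coumarin F8.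
- Suzuki–Miyaura coupling of F6 with F8 (Pd(dppf)Cl2, K3PO4, dioxane) gives 11.

**Step 2.**
- Risk: early γ-lactonisation lowers the nucleophilicity of the ring, so that sulfonation or tar formation beats the Pechmann step.
- Fallback: close the two rings one after the other and form the pyranone by intramolecular alkyne hydroarylation. It sets out from 4 and comes back at 8.
- TsOH (cat.) in toluene under Dean–Stark conditions gives 6-hydroxybenzofuran-2(3H)-one F9.
- Propiolic acid with DCC gives 2-oxo-2,3-dihydrobenzofuran-6-yl propiolate F10.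
- Pd(OAc)2/TFA (or a cationic Au(I) catalyst) effects 6-endo hydroarylation at the unhindered C-5 to give 8.

## Further compounds
F1 | step 4 | 8-[(2,4-dihydroxyphenyl)acetyl]-5,7-dihydroxychroman-2-one | O=C1CCc2c(O)cc(O)c(C(=O)Cc3ccc(O)cc3O)c2O1
F2 | step 4 | 9-(2,4-dihydroxyphenyl)-5-hydroxy-3,4-dihydro-2H,10H-pyrano[2,3-f]chromene-2,10-dione | O=C1CCc2c(O)cc3occ(-c4ccc(O)cc4O)c(=O)c3c2O1
F3 | step 4 | 3-(2,4-dihydroxyphenyl)-5,7-dihydroxy-6-(3-hydroxy-3-methylbutyl)-4H-chromen-4-one | CC(C)(O)CCc1c(O)cc2occ(-c3ccc(O)cc3O)c(=O)c2c1O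
F4 | step 3 | 8-acetyl-5,7-dihydroxychroman-2-one | CC(=O)c1c(O)cc(O)c2c1OC(=O)CC2
F5 | step 3 | 8-[(E)-3-(dimethylamino)acryloyl]-5,7-dihydroxychroman-2-one | CN(C)/C=C/C(=O)c1c(O)cc(O)c2c1OC(=O)CC2
F6 | step 3 | 5-hydroxy-9-iodo-3,4-dihydro-2H,10H-pyrano[2,3-f]chromene-2,10-dione | O=C1CCc2c(O)cc3occ(I)c(=O)c3c2O1
F7 | step 3 | 6-bromo-7-hydroxycoumarin | O=c1ccc2cc(Br)c(O)cc2o1
F8 | step 3 | 7-hydroxy-6-(4,4,5,5-tetramethyl-1,3,2-dioxaborolan-2-yl)coumarin | CC1(C)OB(OC1(C)C)c1cc2ccc(=O)oc2cc1O
F9 | step 2 | 6-hydroxybenzofuran-2(3H)-one | O=C1Cc2ccc(O)cc2O1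
F10 | step 2 | 2-oxo-2,3-dihydrobenzofuran-6-yl propiolate | C#CC(=O)Oc1ccc2c(c1)OC(=O)C2
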